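Two questions stand here, and both ask the same thing: by what factor does the rate at a fixed conversion grow with the charge of enzyme?

all flasks: starting material 30 mM; enzyme 0.78 µM
- Thursday's: added ligand 2.3 µM; the very flask that is asked about, followed so far
- Monday's: added ligand 1.1 µM; run made earlier
- flask: added ligand 2.3 µM

- Thursday's (time / min: target / %, starting material / %): 4.00: 0.4, 98.7; 8.00: 2.4, 98.8; 10.0: 1.0, 98.0; 15.0: 3.3, 96.8; 20.0: 3.1, 96.4; 25.0: 4.9, 94.7
- Monday's (time / min: target / %, starting material / %): 3.00: 1.1, 98.8; 4.00: 0.1, 98.8; 6.00: 1.3, 97.8; 10.0: 2.5, 97.5; 15.0: 3.5, 97.2; 25.0: 5.3, 95.1; 40.0: 7.1, 90.9

(readings scatter by 0.5 percentage points)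

- factor on the rate of making target when 30% of the starting material are converted if enzyme is charged twice over
- factor on the rate when 30% of the starting material are converted if enzyme is charged at 8.0 µM instead

- steps that have been proposed: starting material + enzyme -> target + enzyme; enzyme + added ligand <-> idle complex; 2 enzyme <-> resting dimer
- no earlier run changes the charge of enzyme; that part of a forecast is a guess

I build the flask up one process at a time. First comes the main step alone. Enzyme leaves that step as it entered, so the rate is free enzyme times a function of conversion, and this integrates in closed form:

integral of d(conversion) / function(conversion) = free enzyme × time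

So with the same starting material, more free enzyme reaches 30% sooner, with the same composition. The factor on the rate there is simply the factor on free enzyme, and 30% drops out. With the main step alone, the factors are 2 and 10.3.

Next I add the ligand. Thursday's run has twice the ligand of Monday's run. Yet at 25.0 min Thursday's run shows 4.9% target against 5.3% in Monday's run, with a scatter of 0.5 percentage points on each reading. So the ligand leaves my number where it was, as far as these runs show.

Last I add the dimer, which grows as the square of free enzyme. Where resting dimer far outweighs free enzyme and idle complex, it is the resting state, and free enzyme grows as the square root of the charge. A reservoir of dimer fits the two runs, and so does weak binding of the ligand. No run changes the enzyme, so my choice is a guess. I commit to the dimer: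

doubling: 1.41

8.0 µM against 0.78 µM: 3.20

This is the square-root factor: the square root of the ratio of two enzyme charges.

The forecast differs from my reckoning, giving 1.7 and 5.8 in the words “I take an intermediate value”.

The flask gives 1.43 on doubling and 3.29 at 8.0 µM.

    starting material + enzyme → target + enzyme, rate k1*[starting material]*[enzyme]/(1 + ([starting material]/Km1) + ([target]/Kp1)) (19.0 mM, 35.9 mM, k = 2440 M⁻¹ s⁻¹)
    enzyme + added ligand ⇌ idle complex, settled at all times (K = 2.77 × 10⁵ M⁻¹)
    2 enzyme ⇌ resting dimer, settled at all times (K = 2.77 × 10⁸ M⁻¹)

My square-root factors, 1.41 for doubling and 3.20 for the second charge, sit close to these two results. At 50.0 min in the flask, resting dimer holds nearly all of the catalyst, 92.5%, against 4.63% as free enzyme and 2.92% as idle complex. A simulated run takes away the joining of enzyme into dimer, and the apparent order in enzyme at 30% conversion moves from 0.52 to 1.0.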